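Put the flasks and the earlier runs side by side, and look at what heat does to the product.

| flask | substrate | gas phase | catalyst | temperature | remark | time |
|---|---|---|---|---|---|---|
| amber | 0.25 M | 24 mM (held) | 0.18 mM | 42 °C | run made earlier |  |
| green | 0.25 M | 24 mM (held) | 0.20 mM | 59 °C | run made earlier |  |
| teal | 0.25 M | 24 mM (held) | 0.28 mM | 42 °C | run made earlier |  |
| cedar | 0.25 M | 24 mM (held) | 0.15 mM |  | at 35 °C throughout | 3.0 h |
| oak | 0.25 M | 24 mM (held) | 0.25 mM |  | at 35 °C until 1.5 h, from then on at 65 °C | 3.0 h |

| run | time / min | product / % | substrate / % |
|---|---|---|---|
| amber | 15.0 | 3.9 | 95.6 |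
| amber | 40.0 | 9.1 | 90.2 |
| amber | 80.0 | 18.6 | 83.3 |
| amber | 120 | 22.2 | 75.7 |
| green | 10.0 | 0.3 | 98.8 |
| green | 20.0 | 3.1 | 96.1 |
| green | 30.0 | 5.1 | 93.4 |
| green | 40.0 | 7.9 | 95.2 |
| teal | 15.0 | 3.5 | 97.3 |
| teal | 40.0 | 10.0 | 90.4 |
| teal | 80.0 | 17.0 | 81.3 |
| teal | 120 | 23.5 | 77.3 |

(standard deviation of a reading: 1 percentage point)

* the winner by amount of product, in percent of the substrate charged; "neither" if no more than 2 percentage points parts them (cedar / oak / neither)
* how much product is there at the end, in percent of the substrate charged: cedar
* how much product is there at the end, in percent of the substrate charged: oak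

- at the start none of the gas phase is in solution

Here is the oddity. Green, at 59 °C with 0.20 mM of catalyst, holds 7.9% product at 40.0 min, less than the 9.1% of amber at 42 °C with 0.18 mM. The gap is within the scatter, but you expected a gain from the heat. Teal and amber stand level within the scatter at their last readings, 23.5% and 22.2%, despite their different catalyst, so a slow passage of the gas phase into solution could make the slopes equal. My reading, which these runs do not prove, is that the step also runs backward and that heat shifts its balance toward substrate, which would mean thermodynamic rather than kinetic control in a hot flask.

So measure the position. The hot ratio, green's product fraction over its substrate fraction at the last reading, reads 0.0830, with the scatter of those two readings. The symmetric case is the zero of the scale: at a ratio of one, product and substrate each hold half the charge. With substrate and product taken as the whole charge, any ratio gives a product fraction of ratio over one plus ratio, here 7.66%. Green's product was still rising at its last reading, which pulls this estimate up, while oak's 65 °C is hotter than green's 59 °C, which on my reading pulls it down, so I take it as it stands for oak. Amber's ratio as read at 80.0 min, 0.223, stands in for oak at 1.5 h, and it is higher than the hot ratio, so I expect oak to run backward once heated. Cedar stays cool, and amber's average slope carried to 3.0 h gives 33.3%. My reckoning therefore has cedar winning.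

The forecast says oak, with 31% for cedar and 37% for oak, on the ground that “temperature dependence is weak”. The flasks give 35.7% in cedar and 9.45% in oak, so cedar wins.

    gas phase ⇌ dissolved gas, rate k1*(csat - [dissolved gas]) (kL = 2.30 /h)
    substrate + dissolved gas + catalyst ⇌ catalyst + product (K = 40.0 /M, k = 5.10 × 10⁵ /M²/h, Ea = 37.0 kJ/mol, ΔH = −66.0 kJ/mol)
    (constants at 35 °C)

Oak falls from 22.8% product at 1.50 h to 9.45% at 3.00 h, a ratio of 0.104, beside the 0.0830 read from green. Now take a neighbour of oak charged with 0.62 M of substrate. The ratio compares fractions of the charge and the gas phase is held as in oak, so the same reckoning again gives 7.66%. That neighbour ends at a ratio of 0.0960, with 8.76% of its charge as product at 3.00 h.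

The data are simulated with constants of no real substance; scatter was added.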